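(The numbers are made up; no experiment stands behind them.)

I count every amount in percent of the L charged, with one L.Q as two, so that the four flasks stand on one scale.

in all of them: L 0.10 M; time 80 min
- cedar: temperature 80 °C
- larch: at 100 °C until 15 min, from then on at 60 °C
- birch: temperature 100 °C
- oak: temperature 60 °C

    L + 2 Q → 3 Q (k1 = 1.64 M⁻² s⁻¹, Ea1 = 56.0 kJ mol⁻¹)
    L → Q (k2 = 8.29 × 10⁻⁵ s⁻¹, Ea2 = 114 kJ mol⁻¹)
    Q → G (k3 = 4.64 × 10⁻⁴ s⁻¹, Ea3 = 113 kJ mol⁻¹)
    L → E (k4 = 7.56 × 10⁻⁷ s⁻¹, Ea4 = 119 kJ mol⁻¹)
    L + Q → L.Q (k5 = 0.00905 M⁻¹ s⁻¹, Ea5 = 75.0 kJ mol⁻¹)
    (constants at 80 °C)

- the flask with the highest amount of Q, in percent of the L charged ("all alike" if they lie within 1.5 percentage points) (cedar / larch / birch / oak / all alike)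
- final Q, as a percentage of the L charged, in cedar
- final Q, as a percentage of the L charged, in larch
- final Q, as a percentage of the L charged, in birch
- final Q, as a percentage of the L charged, in oak

- a species is counted by the L in it: one L.Q counts as two
- for a step with 2 of a species take k times the square, and two of it per event
- at 80 °C the constants are as listed, elsewhere as the activation energies make them

The charge holds L and no Q, so the first Q has to come from the direct conversion of L, and the autocatalytic step waits for it. That middle stretch is hard by hand, but the two ends are not.

At the cold end, in oak at 60 °C, I take L at its charge, so Q goes both to G and into L.Q at steady rate constants, and together these give Q a lifetime of 69.1 min, shorter than the run of 80 min. So I let the direct conversion feed Q at a constant rate against that loss, and at the end of the run this gives 2.29% of the charge. This figure is rough, since I leave out the autocatalytic step.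

At the hot end, in birch at 100 °C, L has a lifetime of 25.1 min on the direct conversion, while Q lasts 4.57 min on its way to G, so on these two steps Q goes sooner than L does. Late in the run, with Q small, I drop the autocatalytic step and the binding, and a plain chain remains: L to Q to G. Q then follows L at a fixed share, a quasi-steady state. That share is the rate constant of the direct conversion divided by the loss constant of Q minus that same constant, here 0.222. I call it the tail ratio: Q per L once the burst is over.

But how much L remains? The other steps also draw on L, so L in birch ends below what the direct conversion leaves, 4.12%. Q in birch therefore ends below about 0.915%. Cedar and larch lie between the ends, and there my reckoning stops without a number.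

The forecast names cedar, with 23% there, 10% in larch, 0% in birch and 2.7% in oak, and says of larch that “the cooling then largely freezes that amount”.

The run puts cedar highest at 21.5%, with larch at 10.4%, oak at 2.77% and birch at 0.292%. Birch at 80.0 min still holds L at 1.33%, and the tail ratio times that gives 0.295%. Cedar stands elsewhere: at 80 °C the ratio is 0.218, so its L of 2.84% corresponds to 0.619%, less than the Q it holds. At 800 min cedar reads L 0.0200% and Q 0%, where the ratio gives 0.00436%.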